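**Retrosynthetic overview**

- The plan rests on ring B: the prenyl CH2 sits on C3, ortho to the free C4–OH and next to the C2–OMe. This ortho-allylphenol pattern is what an aromatic Claisen shift from O4 leaves behind.
- After removal of the two ring A MOM groups, the C3–CH2 bond is disconnected, leading back to the 4-O-(2-methylbut-3-en-2-yl) ether of the bis-MOM chalcone.
- The enone C=C is disconnected by Claisen–Schmidt condensation into the ring B aldehyde carrying the tertiary allyl ether and 3,4-bis(methoxymethoxy)acetophenone.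
- The tertiary allyl ether comes from 4-hydroxy-2-methoxybenzaldehyde by O-propargylation with 3-chloro-3-methylbut-1-yne and semihydrogenation.
- No ring is formed in the route: both benzene rings are bought, and the only stereo element, the E enone, is set in the condensation.

Key step: step 5

Remark: the β-hydroxy ketone 7 and the dienone 9 form as racemates and are consumed in the flask in which they arise, so neither stereocentre reaches an isolated compound.

**Route**

Step 1
Reactants: 1 4-hydroxy-2-methoxybenzaldehyde; 2 3-chloro-3-methylbut-1-yne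
Product: 3 2-methoxy-4-(2-methylbut-3-yn-2-yloxy)benzaldehyde
Conditions: CuCl2·2H2O (cat.), DBU, MeCN, 0 °C
Reagents that add atoms: none
Why: Copper-catalysed O-alkylation of a phenol with a tertiary propargylic chloride (propargylic substitution through a copper acetylide) is the standard entry to aryl 1,1-dimethylpropargyl ethers, tolerates acceptor-substituted phenols and leaves the aldehyde untouched at 0 °C.

Step 2
Reactants: 3 2-methoxy-4-(2-methylbut-3-yn-2-yloxy)benzaldehyde
Product: 4 2-methoxy-4-(2-methylbut-3-en-2-yloxy)benzaldehyde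
Conditions: H2 (1 atm), Pd/CaCO3 poisoned with Pb(OAc)2, quinoline, EtOAc, rt, stopped after one equivalent of H2
Reagents that add atoms: none
Why: Lindlar semihydrogenation adds one equivalent of H2 to the terminal alkyne on lead-poisoned palladium and should stop at the alkene, while the aldehyde and the aryl ether are not reduced under these conditions.

Step 3
Reactants: 5 3,4-dihydroxyacetophenone
Product: 6 3,4-bis(methoxymethoxy)acetophenone
Conditions: MOMCl (2.5 equiv), iPr2NEt, CH2Cl2, 0 °C to rt
Reagents that add atoms: chloromethyl methyl ether (MOMCl), COCCl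
Why: Williamson-type O-alkylation of both phenols with the reactive α-chloro ether gives the bis-MOM ether, which is stable to hydroxide and to heat and is removed later by mild acid.

Step 4
Reactants: 4 2-methoxy-4-(2-methylbut-3-en-2-yloxy)benzaldehyde; 6 3,4-bis(methoxymethoxy)acetophenone
Product: 8 (E)-1-[3,4-bis(methoxymethoxy)phenyl]-3-[2-methoxy-4-(2-methylbut-3-en-2-yloxy)phenyl]prop-2-en-1-one, via β-hydroxy ketone 7 (not isolated)
Conditions: KOH, EtOH/H2O, 0 °C to rt
Reagents that add atoms: none
Why: Claisen–Schmidt condensation, in which the potassium enolate of the methyl ketone adds to the non-enolisable aldehyde and aldol 7 loses water by E1cB to the conjugated, thermodynamically preferred E enone; the tertiary allyl ether and the MOM ethers are stable to base at room temperature.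

Step 5
Reactants: 8 (E)-1-[3,4-bis(methoxymethoxy)phenyl]-3-[2-methoxy-4-(2-methylbut-3-en-2-yloxy)phenyl]prop-2-en-1-one
Product: 10 (E)-1-[3,4-bis(methoxymethoxy)phenyl]-3-[4-hydroxy-2-methoxy-3-(3-methylbut-2-enyl)phenyl]prop-2-en-1-one, via ortho-dienone 9 (not isolated)
Conditions: N,N-diethylaniline (degassed), 130 °C, Ar, dark
Reagents that add atoms: none
Why: Thermal aromatic Claisen rearrangement: a concerted suprafacial [3,3] shift through a chair transition state joins the terminal CH2 of the 2-methylbut-3-en-2-yl group to ring B C3 while the O4–CMe2 bond breaks, giving dienone 9, which enolises to phenol 10; the allylic transposition turns the tertiary ether into the linear 3-methylbut-2-enyl group. The closest known reaction type is the ortho-Claisen rearrangement of aryl 1,1-dimethylallyl ethers to ortho-prenylphenols, as in 7-(1,1-dimethylallyloxy)coumarins and 4-O-substituted resorcinol carbonyl compounds. No ring closes and no stereocentre remains, because the sp3 centre at C3 of 9 is erased on tautomerisation and the E enone is not touched. The step needs migration to C3 and not to C5: the 2-methoxy group is in push–pull conjugation through C1 with the enone, which raises the C3–C4 π-bond order and lowers that of C4–C5, so O4–C4=C3 is the better allyl vinyl ether unit, and the migrating terminus is an unhindered CH2 that fits between the two oxygens. The gem-dimethyl group weakens the O–C bond so the shift should run near 130 °C, below the temperature at which the MOM ethers or the enone react, and the weakly basic amine solvent suppresses acid-induced ionisation of the tertiary ether and chroman formation.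

Step 6
Reactants: 10 (E)-1-[3,4-bis(methoxymethoxy)phenyl]-3-[4-hydroxy-2-methoxy-3-(3-methylbut-2-enyl)phenyl]prop-2-en-1-one
Product: 11 licoagrochalcone C, (E)-1-(3,4-dihydroxyphenyl)-3-[4-hydroxy-2-methoxy-3-(3-methylbut-2-enyl)phenyl]prop-2-en-1-one
Conditions: 3 M aq. HCl, MeOH, rt, quenched with NaHCO3 on completion
Reagents that add atoms: none
Why: Acid-catalysed acetal cleavage (MOM deprotection), in which each methoxymethyl group leaves as an oxocarbenium ion trapped by methanol as dimethoxymethane, frees both ring A phenols, while the aryl methyl ether, the enone and, at room temperature and this acid strength, the prenyl alkene should be left alone.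

**Compound list**

1 | 4-hydroxy-2-methoxybenzaldehyde | COc1cc(O)ccc1C=O | starting material
2 | 3-chloro-3-methylbut-1-yne | C#CC(C)(C)Cl | starting material
3 | 2-methoxy-4-(2-methylbut-3-yn-2-yloxy)benzaldehyde | COc1cc(OC(C)(C)C#C)ccc1C=O | intermediate
4 | 2-methoxy-4-(2-methylbut-3-en-2-yloxy)benzaldehyde | COc1cc(OC(C)(C)C=C)ccc1C=O | intermediate
5 | 3,4-dihydroxyacetophenone | CC(=O)c1ccc(O)c(O)c1 | starting material
6 | 3,4-bis(methoxymethoxy)acetophenone | CC(=O)c1ccc(OCOC)c(OCOC)c1 | intermediate
7 | 1-[3,4-bis(methoxymethoxy)phenyl]-3-hydroxy-3-[2-methoxy-4-(2-methylbut-3-en-2-yloxy)phenyl]propan-1-one (racemic, not isolated) | COCOc1ccc(C(=O)CC(O)c2ccc(OC(C)(C)C=C)cc2OC)cc1OCOC | intermediate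
8 | (E)-1-[3,4-bis(methoxymethoxy)phenyl]-3-[2-methoxy-4-(2-methylbut-3-en-2-yloxy)phenyl]prop-2-en-1-one | COCOc1ccc(C(=O)/C=C/c2ccc(OC(C)(C)C=C)cc2OC)cc1OCOC | intermediate
9 | (E)-1-[3,4-bis(methoxymethoxy)phenyl]-3-[2-methoxy-3-(3-methylbut-2-enyl)-4-oxocyclohexa-1,5-dienyl]prop-2-en-1-one (racemic, not isolated) | COCOc1ccc(C(=O)/C=C/C2=C(OC)C(CC=C(C)C)C(=O)C=C2)cc1OCOC | intermediate
10 | (E)-1-[3,4-bis(methoxymethoxy)phenyl]-3-[4-hydroxy-2-methoxy-3-(3-methylbut-2-enyl)phenyl]prop-2-en-1-one | COCOc1ccc(C(=O)/C=C/c2ccc(O)c(CC=C(C)C)c2OC)cc1OCOC | intermediate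
11 | licoagrochalcone C, (E)-1-(3,4-dihydroxyphenyl)-3-[4-hydroxy-2-methoxy-3-(3-methylbut-2-enyl)phenyl]prop-2-en-1-one | COc1c(/C=C/C(=O)c2ccc(O)c(O)c2)ccc(O)c1CC=C(C)C | target

**Step count**

Total step count: 6. Longest linear sequence: 5 steps (1 → 3 → 4 → 8 → 10 → 11); step 3 is a one-step side branch.

**Steps most likely to fail**

Step 5. The allyl unit may migrate to C5 instead of C3, or the tertiary C–O bond may break heterolytically with loss of isoprene, so that the C3–CH2 bond is not formed cleanly. The fallback makes that bond by directed ortho-metalation and sets out from 1.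
- Treatment of 1 with MOMCl and iPr2NEt in CH2Cl2 should give 2-methoxy-4-(methoxymethoxy)benzaldehyde F1.
- Addition of lithium N-methylpiperazide in THF at −20 °C masks the aldehyde as lithium [2-methoxy-4-(methoxymethoxy)phenyl](4-methylpiperazin-1-yl)methanolate F2, which is not isolated.
- n-BuLi then removes the C3 proton flanked by OMe and OMOM to give lithium [3-lithio-2-methoxy-4-(methoxymethoxy)phenyl](4-methylpiperazin-1-yl)methanolate F3, also not isolated.
- Alkylation with prenyl bromide (CuBr·SMe2 cat.) gives lithium [2-methoxy-4-(methoxymethoxy)-3-(3-methylbut-2-enyl)phenyl](4-methylpiperazin-1-yl)methanolate F4, which on aqueous work-up releases 2-methoxy-4-(methoxymethoxy)-3-(3-methylbut-2-enyl)benzaldehyde F5.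
- Condensation of F5 with 6 under the conditions of step 4 passes through 1-[3,4-bis(methoxymethoxy)phenyl]-3-hydroxy-3-[2-methoxy-4-(methoxymethoxy)-3-(3-methylbut-2-enyl)phenyl]propan-1-one F6 (not isolated) to (E)-1-[3,4-bis(methoxymethoxy)phenyl]-3-[2-methoxy-4-(methoxymethoxy)-3-(3-methylbut-2-enyl)phenyl]prop-2-en-1-one F7.
- The acid treatment of step 6 removes all three MOM groups from F7 and returns to the route at 11.

Step 6. Under acid the C4 phenol may add to the neighbouring prenyl alkene (chroman closure), or the alkene may be hydrated, in competition with acetal cleavage. The fallback replaces the acid-labile groups by fluoride-labile ones and sets out from 5.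
- SEMCl and iPr2NEt in CH2Cl2 should give 3,4-bis{[2-(trimethylsilyl)ethoxy]methoxy}acetophenone F8.
- Condensation of F8 with 4 under the conditions of step 4 passes through 1-(3,4-bis{[2-(trimethylsilyl)ethoxy]methoxy}phenyl)-3-hydroxy-3-[2-methoxy-4-(2-methylbut-3-en-2-yloxy)phenyl]propan-1-one F9 (not isolated) to (E)-1-(3,4-bis{[2-(trimethylsilyl)ethoxy]methoxy}phenyl)-3-[2-methoxy-4-(2-methylbut-3-en-2-yloxy)phenyl]prop-2-en-1-one F10.
- Heating F10 as in step 5 passes through (E)-1-(3,4-bis{[2-(trimethylsilyl)ethoxy]methoxy}phenyl)-3-[2-methoxy-3-(3-methylbut-2-enyl)-4-oxocyclohexa-1,5-dienyl]prop-2-en-1-one F11 (not isolated) to (E)-1-(3,4-bis{[2-(trimethylsilyl)ethoxy]methoxy}phenyl)-3-[4-hydroxy-2-methoxy-3-(3-methylbut-2-enyl)phenyl]prop-2-en-1-one F12.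
- Bu4NF in THF/DMPU at 50 °C under argon, followed by NH4Cl work-up, cleaves both SEM ethers of F12 without acid and returns to the route at 11.

Step 2. Hydrogenation may run past the alkene to the saturated tert-pentyl ether, which cannot rearrange and is hard to separate. The fallback avoids the alkyne altogether and sets out from 1: palladium-catalysed O-allylation with tert-butyl 2-methylbut-3-en-2-yl carbonate (Pd(PPh3)4 cat., THF, 0 °C) proceeds by decarboxylative formation of a 1,1-dimethylallyl palladium complex that the phenoxide attacks at the more substituted terminus. This should give the tertiary allyl ether directly and return to the route at 4.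

**Further compounds**

F1 | step 5 | 2-methoxy-4-(methoxymethoxy)benzaldehyde | COCOc1ccc(C=O)c(OC)c1
F2 | step 5 | lithium [2-methoxy-4-(methoxymethoxy)phenyl](4-methylpiperazin-1-yl)methanolate (racemic, not isolated) | COCOc1ccc(C(O[Li])N2CCN(C)CC2)c(OC)c1
F3 | step 5 | lithium [3-lithio-2-methoxy-4-(methoxymethoxy)phenyl](4-methylpiperazin-1-yl)methanolate (racemic, not isolated) | COCOc1ccc(C(O[Li])N2CCN(C)CC2)c(OC)c1[Li]
F4 | step 5 | lithium [2-methoxy-4-(methoxymethoxy)-3-(3-methylbut-2-enyl)phenyl](4-methylpiperazin-1-yl)methanolate (racemic, not isolated) | COCOc1ccc(C(O[Li])N2CCN(C)CC2)c(OC)c1CC=C(C)C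
F5 | step 5 | 2-methoxy-4-(methoxymethoxy)-3-(3-methylbut-2-enyl)benzaldehyde | COCOc1ccc(C=O)c(OC)c1CC=C(C)C
F6 | step 5 | 1-[3,4-bis(methoxymethoxy)phenyl]-3-hydroxy-3-[2-methoxy-4-(methoxymethoxy)-3-(3-methylbut-2-enyl)phenyl]propan-1-one (racemic, not isolated) | COCOc1ccc(C(=O)CC(O)c2ccc(OCOC)c(CC=C(C)C)c2OC)cc1OCOC
F7 | step 5 | (E)-1-[3,4-bis(methoxymethoxy)phenyl]-3-[2-methoxy-4-(methoxymethoxy)-3-(3-methylbut-2-enyl)phenyl]prop-2-en-1-one | COCOc1ccc(C(=O)/C=C/c2ccc(OCOC)c(CC=C(C)C)c2OC)cc1OCOC
F8 | step 6 | 3,4-bis{[2-(trimethylsilyl)ethoxy]methoxy}acetophenone | CC(=O)c1ccc(OCOCC[Si](C)(C)C)c(OCOCC[Si](C)(C)C)c1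
F9 | step 6 | 1-(3,4-bis{[2-(trimethylsilyl)ethoxy]methoxy}phenyl)-3-hydroxy-3-[2-methoxy-4-(2-methylbut-3-en-2-yloxy)phenyl]propan-1-one (racemic, not isolated) | C[Si](C)(C)CCOCOc1ccc(C(=O)CC(O)c2ccc(OC(C)(C)C=C)cc2OC)cc1OCOCC[Si](C)(C)C
F10 | step 6 | (E)-1-(3,4-bis{[2-(trimethylsilyl)ethoxy]methoxy}phenyl)-3-[2-methoxy-4-(2-methylbut-3-en-2-yloxy)phenyl]prop-2-en-1-one | C[Si](C)(C)CCOCOc1ccc(C(=O)/C=C/c2ccc(OC(C)(C)C=C)cc2OC)cc1OCOCC[Si](C)(C)C
F11 | step 6 | (E)-1-(3,4-bis{[2-(trimethylsilyl)ethoxy]methoxy}phenyl)-3-[2-methoxy-3-(3-methylbut-2-enyl)-4-oxocyclohexa-1,5-dienyl]prop-2-en-1-one (racemic, not isolated) | C[Si](C)(C)CCOCOc1ccc(C(=O)/C=C/C2=C(OC)C(CC=C(C)C)C(=O)C=C2)cc1OCOCC[Si](C)(C)C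
F12 | step 6 | (E)-1-(3,4-bis{[2-(trimethylsilyl)ethoxy]methoxy}phenyl)-3-[4-hydroxy-2-methoxy-3-(3-methylbut-2-enyl)phenyl]prop-2-en-1-one | C[Si](C)(C)CCOCOc1ccc(C(=O)/C=C/c2ccc(O)c(CC=C(C)C)c2OC)cc1OCOCC[Si](C)(C)C
F0 | step 2 | none | none
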